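The earlier runs and the new flask are calculated for substances that don't exist; scatter was added.

In a one-step world substrate turns straight into target, and the vessel changes only how much has formed by the stop.

| flask | substrate | capture agent | remark | time |
|---|---|---|---|---|
| north-east | 20 mM | 20 mM | run made earlier |  |
| south | 20 mM | 28 mM | run made earlier |  |
| north-west | 20 mM | 44 mM | run made earlier |  |
| west | 10 mM | 20 mM | run made earlier |  |
| teal | 20 mM (fed, over 6.40 min) | 20.0 mM | all but substrate at the start; substrate goes in evenly over 6.40 min, the run ends at 8.0 min | 8.0 min |
| violet | 20 mM | 20.0 mM | one stirred flow tank at steady state, fed with the mixture as stated, mean residence time 8.0 min |  |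
| grey | 20 mM | 20.0 mM | a closed flask charged with all of it at once and left for 8.0 min | 8.0 min |

- north-east (time / min: target / %, trapped intermediate / %, substrate / %): 2.00: 1, 3, 22; 4.00: 0, 5, 7; 6.00: 11, 8, 2; 8.00: 25, 11, 3
- south (time / min: target / %, trapped intermediate / %, substrate / %): 1.50: 0, 0, 30; 3.00: 1, 0, 11; 5.00: 8, 8, 0; 6.00: 16, 7, 0
- north-west (time / min: target / %, trapped intermediate / %, substrate / %): 0.500: 1, 0, 68; 1.33: 2, 0, 31; 3.00: 1, 3, 11; 6.00: 11, 17, 3
- west (time / min: target / %, trapped intermediate / %, substrate / %): 0.500: 4, 0, 68; 1.33: 0, 2, 38; 3.00: 1, 2, 7; 6.00: 13, 8, 4

(readings scatter by 2 percentage points)

- the stated concentrations are those of everything mixed, before any reaction; amounts are the same in each set-up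
- the feed brings no volume worth counting
- the earlier runs were made in a closed, stirred flask
- a reading or a percentage of target counts all its forms, free or not
- a reading of substrate is of its free form alone

1. the set-up with the highest share of target in all that became target or trapped intermediate, at the outlet or at the end ("none" if the first two lie within 2 percentage points) (teal / violet / grey / none)
2. share of target in all that became target or trapped intermediate, at the outlet or at the end, teal
3. share of target in all that became target or trapped intermediate, at the outlet or at the end, violet
4. share of target in all that became target or trapped intermediate, at the outlet or at the end, grey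

But the north-east run is no such world: at 4.00 min substrate reads 7% and target 0%, so 88.0% of the charge sits in forms no column shows. So the reckoning here takes a hidden pool, reached through the early steps and feeding both products: target by a first-order step, trapped intermediate by reaction with capture agent at concentration T.

Then target over trapped intermediate equals K/T at every age of the pool, where K is the capture level at which the two branches run equally fast, a selectivity factor with a unit. The last rows of the four runs give readings from 28.5 mM to 64.0 mM, with a mean K of 42.6 mM.

In the north-east run, trapped intermediate takes 2.20 mM, less than the 20 mM of capture agent, so T stays near its charge. The share K/(K+T) is then 68.1% for teal, violet and grey alike, which makes the answer none.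

The forecast differs: violet is best, with teal 59%, violet 76% and grey 69%, on the grounds that “mixing history acts only through the age distribution”.

The simulation gives none: teal 65.1%, violet 66.7%, grey 65.9%, the first two, violet and grey, lying 0.80 percentage points apart, inside the margin of 2 points.

    substrate → intermediate A (k = 0.0130 s⁻¹)
    intermediate A → intermediate B (k = 0.0630 s⁻¹)
    intermediate B → intermediate C (k = 0.00240 s⁻¹)
    intermediate C → target (k = 0.00280 s⁻¹)
    intermediate C + capture agent → trapped intermediate (k = 0.0770 M⁻¹ s⁻¹)
    substrate → decomposition product (k = 4.00 × 10⁻⁶ s⁻¹)
    substrate + target ⇌ idle adduct, settled at all times (K = 200 M⁻¹)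

Grey still holds 25.4% of its charge as intermediate C at the end. The share from K stands 2.2 points above grey. For teal left until 80.0 min, K at 20.0 mM again gives 68.1%, and that flask holds 68.6%.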